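Pyrrole ring A shares its N1–C2 bond with lactam ring B, so N1–C2–C(=O) is a hidden α-amino acid. C2 can therefore start as the sp3 stereocentre of L-vinylglycine, sit next to the orthoamide carbon common to rings B, C and D, steer its configuration, and disappear on aromatisation. The route rests on cutting C3=C4: one flask of ring-closing metathesis and MnO2 dehydrogenation turns an N-allyl/C-vinyl pair into ring A. The precursor is the B/C/D tricycle, an imidazolidinone of N-allyl-L-vinylglycine fused to the hydroxylated piperidine and to a 2-aminoimidazoline carried as its neutral N-Boc derivative. Dibromination and Boc removal finish the synthesis.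

Key step: step 9

Atom labels:
- Cα is the α-carbon of the vinylglycine unit (later pyrrole C2).
- Na is its allylated nitrogen (later pyrrole N1).
- N3 is the lactam nitrogen shared by rings B and C.
- Ca is the carbinolamine carbon C–OH shared by rings C and D.
- Cb is the orthoamide carbon shared by rings B, C and D.

Assumption: ring D closes on the face of ring B opposite the vinyl group on Cα. L-vinylglycine should then lead to the target enantiomer, and the minor aminal diastereomer is removed by chromatography at the Boc-protected tricycle.

Design remarks: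
- Na is unmasked before any guanidine is present, so that the imide is hidden as an aza-cyclol and cannot be cleaved by acyl transfer.
- The guanidine is carried as a neutral acylguanidine. No acid is used in the metathesis, because protonation at Na would ionise the orthoamide.
- From step 4 to step 8 every operation is neutral or acidic, which protects the base-sensitive vinylglycine centre.

Step 1
Reactants: 1 L-vinylglycine
Product: 2 N-Boc-L-vinylglycine
Conditions: Boc2O, Et3N, 1,4-dioxane/H2O, 0 °C to rt; citric acid work-up
Reagents that add atoms: di-tert-butyl dicarbonate (Boc2O), CC(C)(C)OC(=O)OC(=O)OC(C)(C)C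
Why: Carbamate formation on the amino acid carboxylate is routine, and Et3N does not deprotonate an α-carbon flanked by a carboxylate, so the S configuration of the chiral pool is kept.

Step 2
Reactants: 2 N-Boc-L-vinylglycine; 3 allyl bromide
Product: 4 N-allyl-N-Boc-L-vinylglycine
Conditions: NaH (2.2 equiv), THF, 0 °C; then 3, 0 °C to rt; cold dilute HCl to pH 3
Reagents that add atoms: none
Why: This is the standard SN2 N-alkylation of a Boc-amino acid through its sodium carboxylate/sodium carbamate dianion, in which the carboxylate charge shields the α-hydrogen, so neither epimerisation nor migration of the vinyl double bond is expected.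

Step 3
Reactants: 5 3-hydroxypiperidin-2-one (racemic)
Product: 6 3-(tert-butyldimethylsilyloxy)piperidin-2-one (racemic)
Conditions: TBSCl, imidazole, DMF, rt
Reagents that add atoms: tert-butyldimethylsilyl chloride (TBSCl), CC(C)(C)[Si](C)(C)Cl
Why: Imidazole-promoted silyl ether formation takes the alcohol and leaves the lactam N–H free, and the racemic centre is irrelevant because step 7 oxidises it away.

Step 4
Reactants: 4 N-allyl-N-Boc-L-vinylglycine
Product: 7 N-allyl-N-Boc-L-vinylglycyl fluoride
Conditions: cyanuric fluoride, pyridine, CH2Cl2, −15 °C; ice-water wash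
Reagents that add atoms: cyanuric fluoride, Fc1nc(F)nc(F)n1
Why: Deoxyfluorination of a carboxylic acid with cyanuric fluoride gives a urethane-protected amino acid fluoride, a class that is isolable, tolerates Boc and, having no N–H, cannot racemise through an oxazolone.

Step 5
Reactants: 6 3-(tert-butyldimethylsilyloxy)piperidin-2-one; 7 N-allyl-N-Boc-L-vinylglycyl fluoride
Product: 9 1-(N-allyl-N-Boc-L-vinylglycyl)-3-(tert-butyldimethylsilyloxy)piperidin-2-one (both ring C3 epimers), via N-trimethylsilyl lactam 8 (not isolated)
Conditions: 6, HMDS, TMSCl (cat.), toluene, reflux, evaporate; then 7, DMAP (5 mol %), CH2Cl2, 0 °C to rt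
Reagents that add atoms: none
Why: N-acylation of an N-silyl lactam by an acyl halide, driven by the Si–F bond and the escape of volatile Me3SiF, forms the imide without any stoichiometric base, so the now more acidic α-hydrogen is left alone.

Step 6
Reactants: 9 silyloxy imide
Product: 10 1-(N-allyl-N-Boc-L-vinylglycyl)-3-hydroxypiperidin-2-one (both ring C3 epimers)
Conditions: HF·pyridine, pyridine/THF, 0 °C to rt
Reagents that add atoms: none
Why: Fluoride-mediated silyl ether cleavage in a buffered acidic medium spares the Boc group and the imide and avoids basic fluoride, which could open the imide or shift the vinyl group.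

Step 7
Reactants: 10 hydroxy imide
Product: 11 1-(N-allyl-N-Boc-L-vinylglycyl)piperidine-2,3-dione
Conditions: Dess–Martin periodinane, CH2Cl2, 0 °C to rt; short silica plug
Reagents that add atoms: none
Why: Dess–Martin oxidation of an α-hydroxy amide to an α-keto amide is a standard non-basic reaction that leaves terminal alkenes, carbamate and Cα untouched and merges the two ring C3 epimers into one compound.

Step 8
Reactants: 11 keto imide; 12 N-Boc-guanidine
Product: 15 N-Boc-protected B/C/D tricycle (Cα S; Ca R; Cb R; vinyl anti to the ring D nitrogen on Cb; OH syn to Na), via amino imide trifluoroacetate 13 (not isolated), via aza-cyclol 14 (not isolated)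
Conditions: TFA/CH2Cl2 (1:4), 0 °C, evaporate with toluene; then 12 (2.5 equiv), 4 Å molecular sieves, MeCN, 0 °C to rt; aqueous work-up, chromatography
Reagents that add atoms: none
Why: Proposed new method: acidolysis frees Na, which on neutralisation by 12 adds 5-exo-trig to the ketone-activated ring carbonyl Cb to give aza-cyclol 14, so that the imide a guanidine would cleave is masked as a plain lactam; one NH2 of 12 then adds reversibly to ketone Ca, the cyclol hydroxyl ionises with push from Na to a planar acylamidinium, and the tethered second NH2 closes ring D 5-exo-trig on the face of ring B anti to the vinyl group on Cα, which sets Cb, while the strain-enforced cis C/D fusion relays this to Ca (OH syn to Na); the closest known reaction types are aza-cyclol formation from N-(α-aminoacyl)lactams, the condensation of guanidines with 1,2-dicarbonyl compounds to hydroxyimidazolines, and anti-selective additions to iminium ions of 5-substituted imidazolidin-4-ones.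

Step 9
Reactants: 15 N-Boc-protected B/C/D tricycle
Product: 17 N-Boc-protected didebromo tetracycle (Ca R; Cb R), via 3-pyrroline tetracycle 16 (not isolated)
Conditions: second-generation Grubbs catalyst RuCl2(=CHPh)(PCy3)(SIMes) (5 mol %), 1,4-benzoquinone (10 mol %), toluene, high dilution, 60 °C; then activated MnO2 (10 equiv), same flask, 80 °C
Reagents that add atoms: none
Why: The benzylidene exchanges first with the less hindered N-allyl terminus, the new alkylidene adds to the neighbouring vinyl group in a [2+2] cycloaddition, and the ruthenacyclobutane cycloreverts with loss of ethylene, which forges C3=C4. The closest known reactions are the ring-closing metathesis of N-allyl vinylglycine derivatives to 3,4-dehydroprolines and one-pot metathesis/dehydrogenation syntheses of pyrroles. Ring A closes as a five-membered ring annulated on ring B across the Na–Cα bond, which is easy because both alkenes sit on adjacent ring atoms and Na can invert to bring them syn. No stereocentre is created: MnO2 removes the Cα–H and one C5–H of 16, both allylic and α to nitrogen, and aromatisation erases Cα, while Ca and Cb carry no hydrogen and stay as set. The chemoselectivity needed (cyclisation over catalyst binding, oligomerisation and vinyl migration) is secured by the Boc group, which makes the guanidine a neutral acylguanidine, by the crowding and low basicity of Na between Cb and Cα, by dilution, and by benzoquinone as hydride trap. No acid is added, since protonation at Na would make it a leaving group and ionise the orthoamide.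

Step 10
Reactants: 17 N-Boc-protected didebromo tetracycle
Product: 18 N-Boc-protected 4,5-dibromo tetracycle (Ca R; Cb S, same geometry, descriptor changed by bromine)
Conditions: NBS (2.1 equiv), THF, −20 °C to rt, dark
Reagents that add atoms: N-bromosuccinimide (NBS), O=C1CCC(=O)N1Br
Why: In this electrophilic aromatic substitution the 2-acyl group deactivates C3 most, so two equivalents of NBS fill C4 and C5 as is usual for 2-acylpyrroles, and any N-bromination of the acylguanidine is reversible and passes bromine on to the ring.

Step 11
Reactants: 18 N-Boc-protected 4,5-dibromo tetracycle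
Product: 19 target CNP0143627.2 (Ca R; Cb S)
Conditions: TFA/CH2Cl2 with 2 % H2O, 0 °C to rt; evaporate; Amberlyst A-21, MeOH
Reagents that add atoms: none
Why: Acidolysis of the tert-butyl carbamate is safe here because Cb now carries only non-basic nitrogens (pyrrole, lactam, guanidinium) and does not ionise, while water keeps Ca hydrated and the cis C/D fusion returns the same configuration after any reversible ionisation at Ca.

Compound list
1 | L-vinylglycine, (S)-2-aminobut-3-enoic acid | N[C@@H](C=C)C(=O)O | starting material
2 | N-Boc-L-vinylglycine, (S)-2-[(tert-butoxycarbonyl)amino]but-3-enoic acid | CC(C)(C)OC(=O)N[C@@H](C=C)C(=O)O | intermediate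
3 | allyl bromide | C=CCBr | starting material
4 | N-allyl-N-Boc-L-vinylglycine, (S)-2-[allyl(tert-butoxycarbonyl)amino]but-3-enoic acid | C=CCN(C(=O)OC(C)(C)C)[C@@H](C=C)C(=O)O | intermediate
5 | 3-hydroxypiperidin-2-one (racemic) | O=C1NCCCC1O | starting material
6 | 3-(tert-butyldimethylsilyloxy)piperidin-2-one (racemic) | O=C1NCCCC1O[Si](C)(C)C(C)(C)C | intermediate
7 | N-allyl-N-Boc-L-vinylglycyl fluoride (S) | C=CCN(C(=O)OC(C)(C)C)[C@@H](C=C)C(F)=O | intermediate
8 | 3-(tert-butyldimethylsilyloxy)-1-(trimethylsilyl)piperidin-2-one | C[Si](C)(C)N1CCCC(O[Si](C)(C)C(C)(C)C)C1=O | intermediate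
9 | 1-(N-allyl-N-Boc-L-vinylglycyl)-3-(tert-butyldimethylsilyloxy)piperidin-2-one, Cα S, both ring C3 epimers | C=CCN(C(=O)OC(C)(C)C)[C@@H](C=C)C(=O)N1CCCC(O[Si](C)(C)C(C)(C)C)C1=O | intermediate
10 | 1-(N-allyl-N-Boc-L-vinylglycyl)-3-hydroxypiperidin-2-one, Cα S, both ring C3 epimers | C=CCN(C(=O)OC(C)(C)C)[C@@H](C=C)C(=O)N1CCCC(O)C1=O | intermediate
11 | 1-(N-allyl-N-Boc-L-vinylglycyl)piperidine-2,3-dione, Cα S | C=CCN(C(=O)OC(C)(C)C)[C@@H](C=C)C(=O)N1CCCC(=O)C1=O | intermediate
12 | N-Boc-guanidine | CC(C)(C)OC(=O)N=C(N)N | starting material
13 | 1-(N-allyl-L-vinylglycyl)piperidine-2,3-dione, present as trifluoroacetate, free base drawn | C=CCN[C@@H](C=C)C(=O)N1CCCC(=O)C1=O | intermediate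
14 | aza-cyclol: B/C bicycle with Na bonded to Cb, Cb–OH, ketone at Ca, Cα S, Cb equilibrating | O=C1CCCN2C(=O)[C@H](C=C)N(CC=C)C12O | intermediate
15 | key-step precursor as N-Boc derivative: imidazolidin-4-one ring B of N-allyl-L-vinylglycine, piperidine ring C, 2-(Boc-imino)imidazolidine ring D; Cα S, Ca R, Cb R; vinyl anti to ring D nitrogen on Cb, OH syn to Na | CC(C)(C)OC(=O)N=C1N[C@@]2(O)CCCN3C(=O)[C@H](C=C)N(CC=C)[C@@]32N1 | intermediate
16 | 3-pyrroline tetracycle, N-Boc; Cα S, Ca R, Cb R | CC(C)(C)OC(=O)N=C1N[C@@]2(O)CCCN3C(=O)[C@@H]4C=CCN4[C@@]32N1 | intermediate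
17 | key-step product as N-Boc derivative: target skeleton without bromine; Ca R, Cb R | CC(C)(C)OC(=O)N=C1N[C@@]2(O)CCCN3C(=O)c4cccn4[C@@]32N1 | intermediate
18 | N-Boc derivative of the target, 4,5-dibromopyrrole; Ca R, Cb S | CC(C)(C)OC(=O)N=C1N[C@@]2(O)CCCN3C(=O)c4cc(Br)c(Br)n4[C@@]32N1 | intermediate
19 | CNP0143627.2; Ca R, Cb S, OH and pyrrole N cis on the C/D fusion | NC1=N[C@@]2(O)CCCN3C(=O)c4cc(Br)c(Br)n4[C@@]32N1 | target

Total step count: 11.
Longest linear sequence: 10 steps (1, 2, 4, 5, 6, 7, 8, 9, 10, 11, from L-vinylglycine). Step 3 lies on the side branch.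

Steps most likely to fail

Step 8 (labelled). Three things may go wrong:
- Acyl transfer from the still open imide to the guanidine may outrun cyclol formation and cleave ring C or strip off the amino acid.
- Proton loss at Cα in the acylamidinium stage may erode configuration.
- The facial bias in the closure of ring D may be too small.

The fallback sets out from 7 and comes back at 15. It reaches the orthoamide by oxidation of an aromatic 2-aminoimidazole, a mode of C–O/C–N bond formation known for this heterocycle. Commercial 1H-imidazo[4,5-b]pyridin-2-amine is converted with Boc2O into tert-butyl (1H-imidazo[4,5-b]pyridin-2-yl)carbamate F1. Its pyridine ring is hydrogenated (PtO2, H2, AcOH) to tert-butyl (4,5,6,7-tetrahydro-1H-imidazo[4,5-b]pyridin-2-yl)carbamate F2. Fluoride 7 acylates the ring N4–H (2,6-lutidine, CH2Cl2; a methanol quench cleaves any N-acylimidazole) to give the N4-(N-allyl-N-Boc-L-vinylglycyl) amide F3. 2-(Phenylsulfonyl)-3-phenyloxaziridine transfers oxygen to the ring-fusion carbon that bears the CH2 group, which gives the hydroxy-4H-imidazole acylamidine F4. TFA removes both Boc groups, and on neutralisation Na adds to the C=N bond at Cb to give the unprotected B/C/D tricycle F5, whose aminal diastereomers are separated. Boc2O then returns 15.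

Step 9. Three things may go wrong:
- The catalyst may be deactivated by binding to the acylguanidine or to Na.
- A ruthenium hydride may move the vinyl double bond into conjugation with the lactam.
- The orthoamide may ionise on heating.

The fallback sets out from 11 and comes back at 16. It keeps the same C3=C4 bond formation but moves it ahead of the nitrogen-rich stage. Carbamate diene 11 is cyclised with the same catalyst to 1-(N-Boc-3,4-dehydro-L-prolyl)piperidine-2,3-dione F6. TFA and then 12, as in step 8, lead through the dehydroproline aza-cyclol F7 to 16, which is now isolated. MnO2 or DDQ takes it to 17.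

Step 5. Three things may go wrong:
- Acyl transfer from the hindered fluoride may be sluggish.
- The activated vinylglycine may epimerise or suffer double-bond migration.
- The Boc group may be lost through cyclisation to an N-carboxyanhydride.

The fallback sets out from 6 and comes back at 9. It carries the vinyl group in latent form, so that a forcing anionic acylation can be used. Commercial N-Boc-L-homoserine lactone is opened with PhSeNa (from PhSeSePh, NaBH4, DMF) to (S)-2-[(tert-butoxycarbonyl)amino]-4-(phenylselanyl)butanoic acid F8. NaH and 3 give its N-allyl derivative F9, and cyanuric fluoride gives the acid fluoride F10. The lithium salt of 6 (n-BuLi, THF, −78 °C) is acylated by F10 to the selenide imide F11. H2O2 oxidises selenium to the selenoxide F12, which undergoes syn elimination at room temperature and unveils the vinyl group of 9.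

Further compounds
F1 | step 8 | tert-butyl (1H-imidazo[4,5-b]pyridin-2-yl)carbamate | CC(C)(C)OC(=O)Nc1nc2ncccc2[nH]1
F2 | step 8 | tert-butyl (4,5,6,7-tetrahydro-1H-imidazo[4,5-b]pyridin-2-yl)carbamate | CC(C)(C)OC(=O)Nc1nc2NCCCc2[nH]1
F3 | step 8 | N4-(N-allyl-N-Boc-L-vinylglycyl) amide of F2 | C=CCN(C(=O)OC(C)(C)C)[C@@H](C=C)C(=O)N1CCCc2[nH]c(NC(=O)OC(C)(C)C)nc21
F4 | step 8 | hydroxy-4H-imidazole acylamidine (both Ca epimers) | C=CCN(C(=O)OC(C)(C)C)[C@@H](C=C)C(=O)N1CCCC2(O)N=C(NC(=O)OC(C)(C)C)N=C12
F5 | step 8 | unprotected B/C/D tricycle | NC1=N[C@@]2(O)CCCN3C(=O)[C@H](C=C)N(CC=C)[C@@]32N1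
F6 | step 9 | 1-(N-Boc-3,4-dehydro-L-prolyl)piperidine-2,3-dione | CC(C)(C)OC(=O)N1CC=C[C@H]1C(=O)N2CCCC(=O)C2=O
F7 | step 9 | dehydroproline aza-cyclol | O=C1CCCN2C(=O)[C@@H]3C=CCN3C12O
F8 | step 5 | (S)-2-[(tert-butoxycarbonyl)amino]-4-(phenylselanyl)butanoic acid | CC(C)(C)OC(=O)N[C@@H](CC[Se]c1ccccc1)C(=O)O
F9 | step 5 | (S)-2-[allyl(tert-butoxycarbonyl)amino]-4-(phenylselanyl)butanoic acid | C=CCN(C(=O)OC(C)(C)C)[C@@H](CC[Se]c1ccccc1)C(=O)O
F10 | step 5 | acid fluoride of F9 | C=CCN(C(=O)OC(C)(C)C)[C@@H](CC[Se]c1ccccc1)C(F)=O
F11 | step 5 | selenide imide | C=CCN(C(=O)OC(C)(C)C)[C@@H](CC[Se]c1ccccc1)C(=O)N1CCCC(O[Si](C)(C)C(C)(C)C)C1=O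
F12 | step 5 | selenoxide of F11 | C=CCN(C(=O)OC(C)(C)C)[C@@H](CC[Se](=O)c1ccccc1)C(=O)N1CCCC(O[Si](C)(C)C(C)(C)C)C1=O
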